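No rate constant is given for this flask of E, D and J, so what can be said must come from the readings of Q in two earlier runs, of which ochre has the asked recipe.

common to all: E 0.10 M; D 0.10 M

|  | J | remark | time |
|---|---|---|---|
| ochre | 2.5 equiv | the very flask that is asked about, followed so far |  |
| grey | 1.7 equiv | run made earlier |  |
| flask | 2.50 equiv |  | 2.0 h |

- ochre (time / min: Q / %): 30.0: 20; 40.0: 24; 50.0: 24
- grey (time / min: Q / %): 30.0: 17; 40.0: 18; 50.0: 18

(readings scatter by 1.5 percentage points)

* when, up to 2.0 h, the flask holds most Q
* the amount of Q, in percent of the E and D together charged, at that time
* the first time at which Q reaches 12 %, in the same percent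

- J is single-handed; E and D are mirror images of each other, charged as a racemate, each of them at the stated concentration
- the handed part of J does not stay in what it makes, so the products of the two hands are mirror images too

A bench rule says that two equal readings in a row mean a finished reaction. Applied to ochre, with 24 % and 24 % at 40.0 min and 50.0 min, it holds Q at that level up to 2.0 h. But the difference of two readings carries a scatter of 2.1 percentage points. The gain of Q per hour from the first to the last ochre reading, as a fraction of the charge, is 0.120 h⁻¹; call it the creep. Between neighbouring readings the creep adds 2 points, which is less than that scatter, a ratio of 0.943. So these two equal ochre readings do not tell a stopped flask from a creeping one, and there the rule ends. The reckoning made here runs the creep on from the last ochre reading: Q is highest at 2.0 h, with 38.0 %, give or take 7.4 points. Ochre and grey stand at a ratio of 1.33 in last readings against 1.47 in J, and on that loose ground Q is taken here to scale with J.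

The forecast differs in the amount: 24.3 % at 2 h, and 12 % reached at 0.13 h, holding that “The reaction then stalls when J is gone”.

The flask gives 41.0 % at 2.00 h, and reaches 12 % at 0.145 h.

    J + E → Q (k = 0.00880 M⁻¹ s⁻¹)
    J + D → X (k = 0.00430 M⁻¹ s⁻¹)
    E ⇌ D (k = 0.300 s⁻¹)
    J ⇌ Z (K = 8.00, k = 0.0100 s⁻¹)

From 1.00 h to 2.00 h the flask's Q gains 0.113 h⁻¹, beside the creep of 0.120 h⁻¹ read from ochre. At 2.00 h the flask still holds 5.47 % of its J as free J, next to 0.114 M of Z, the resting state of J. Scaling the reckoned Q to a neighbour charged with 1.00 equiv of J gives 15.2 %. That neighbour ends with 19.6 % of Q, and with 35.4 % of D.

The readings were generated by integration with constants of no real substance.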